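The ring is opened between the ketone carbon C1 and C2, the alkene carbon that bears the CH2OH group (C7). This exploits the 2-(hydroxymethyl)enone C1(=O)–C2(C7H2OH)=C3H of the cyclohexenone: C2 is a 2-metallated allylic alcohol, C1 an aldehyde. An intramolecular Nozaki–Hiyama–Kishi reaction closes the six-membered ring with both unsaturated esters already in place. Its precursor is an open-chain (Z)-vinyl iodide aldehyde. C5 and C6 come from one Evans syn aldol. C4 is relayed from C6 by an Evans–Tishchenko reduction with tiglaldehyde, which in the same operation installs the tiglate and leaves only O4 free for the angelate.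

Key step: step 8

Remark: atom labels follow the target ring and are kept for the open-chain compounds (C1 ketone carbon, C2 alkene carbon with C7H2OH, C3 alkene CH, C4 CH–O-angelate, C5 CH–isopropyl, C6 CH–O-tiglate). Compounds 1, 2, 6, 10 and 13 are taken as purchasable. TBS = tert-butyldimethylsilyl, TBDPS = tert-butyldiphenylsilyl.

Step 1
Reactants: 1 (R)-4-benzyl-3-(3-methylbutanoyl)oxazolidin-2-one; 2 (tert-butyldimethylsilyloxy)acetaldehyde
Product: 4 (R)-4-benzyl-3-[(2R,3R)-4-(tert-butyldimethylsilyloxy)-3-hydroxy-2-isopropylbutanoyl]oxazolidin-2-one, via boron enolate 3 (not isolated)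
Conditions: Bu2BOTf, Et3N, CH2Cl2, 0 °C; then 2, −78 to 0 °C; then MeOH, pH 7 buffer, H2O2
Reagents that add atoms: none
Why: Evans syn aldol, in which the (Z)-boron enolate 3 reacts through a Zimmerman–Traxler chair whose open face is fixed by the (R)-benzyl group of the auxiliary, so C5 and C6 (5,6-syn) should both be set in this one event.

Step 2
Reactants: 4 aldol adduct
Product: 5 (2R,3R)-4-(tert-butyldimethylsilyloxy)-3-hydroxy-2-isopropyl-N-methoxy-N-methylbutanamide
Conditions: MeONHMe·HCl, AlMe3, CH2Cl2, −10 °C to rt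
Reagents that add atoms: N,O-dimethylhydroxylamine hydrochloride, CNOC.Cl
Why: Weinreb transamidation with the aluminium amide, which the free C6 hydroxyl should deliver as its aluminium alkoxide to the exocyclic imide carbonyl despite the α-isopropyl branch, leaving C5, C6 and the TBS ether untouched.

Step 3
Reactants: 5 Weinreb amide; 6 tert-butyl(diphenyl)(prop-2-yn-1-yloxy)silane
Product: 8 ynone TBSO–C1H2–C6H(OH)–C5H(iPr)–C4(=O)–C3≡C2–C7H2–OTBDPS (5R,6R), via lithium acetylide 7 (not isolated)
Conditions: 6 (3.2 equiv), n-BuLi, THF, −78 °C; then 5, −78 to −20 °C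
Reagents that add atoms: none
Why: Weinreb ketone synthesis, in which the chelated tetrahedral adduct prevents over-addition, one equivalent of 7 serves as base for the hydroxyl, and the slim alkynyl nucleophile should tolerate the hindered amide.

Step 4
Reactants: 8 ynone
Product: 9 (Z)-β-iodoenone TBSO–C1H2–C6H(OH)–C5H(iPr)–C4(=O)–C3H=C2(I)–C7H2–OTBDPS (2Z,5R,6R)
Conditions: NaI, AcOH, MeCN, rt
Reagents that add atoms: sodium iodide, [Na+].[I-]
Why: Conjugate hydroiodination of an ynone is a kinetic anti addition (iodide to C2, proton to C3) known to give the Z isomer, which places iodine cis to C4 as the ring closure requires, and the weakly acidic medium should keep the C6 hydroxyl from adding to C2.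

Step 5
Reactants: 9 (Z)-β-iodoenone; 10 (E)-2-methylbut-2-enal (tiglaldehyde)
Product: 12 4-hydroxy 6-tiglate TBSO–C1H2–C6H(O-tiglate)–C5H(iPr)–C4H(OH)–C3H=C2(I)–C7H2–OTBDPS (2Z,4R,5S,6R), via mixed hemiacetal 11 (not isolated)
Conditions: SmI2 (0.3 equiv, premixed with 10), 10 (6 equiv), THF, −10 °C
Reagents that add atoms: none
Why: Evans–Tishchenko reduction, in which the samarium-bound hemiacetal 11 passes its hydride intramolecularly to the C4 ketone through a chair-like bicyclic transition state, so C4 should be set 4,6-anti from C6 while the aldehyde ends up as the tiglate on O6 and O4 stays free.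

Step 6
Reactants: 12 4-hydroxy 6-tiglate; 13 angelic acid, (Z)-2-methylbut-2-enoic acid
Product: 15 4-angelate 6-tiglate TBSO–C1H2–C6H(O-tiglate)–C5H(iPr)–C4H(O-angelate)–C3H=C2(I)–C7H2–OTBDPS (2Z,4R,5S,6R), via mixed anhydride 14 (not isolated)
Conditions: 13, 2,4,6-trichlorobenzoyl chloride, Et3N, toluene, rt; then 12, 75 °C, no DMAP
Reagents that add atoms: none
Why: Yamaguchi-type mixed-anhydride esterification without a nucleophilic catalyst is the protocol known to keep the Z geometry of angelates, and the poorly electrophilic tiglate should not migrate; no stereocenter is touched.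

Step 7
Reactants: 15 4-angelate 6-tiglate
Product: 17 aldehyde O=C1H–C6H(O-tiglate)–C5H(iPr)–C4H(O-angelate)–C3H=C2(I)–C7H2–OTBDPS (2Z,4R,5S,6R), via primary alcohol 16 (not isolated)
Conditions: TEMPO (cat.), PhI(OAc)2, Bi(OTf)3 (cat.), wet MeCN, rt
Reagents that add atoms: none
Why: One-pot oxidative desilylation, in which Bi(OTf)3 cleaves the primary alkyl TBS ether but not the TBDPS ether and the TEMPO/PhI(OAc)2 oxidation consumes alcohol 16 as it forms, which should leave little time for tiglate migration from O6 to O1.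

Step 8
Reactants: 17 aldehyde
Product: 19 (4S,5S,6R)-4-angeloyloxy-2-(tert-butyldiphenylsilyloxymethyl)-5-isopropyl-6-tigloyloxycyclohex-2-en-1-ol (both C1 epimers), via alkenylchromium 18 (not isolated)
Conditions: CrCl2 (8 equiv), NiCl2 (2 mol %), degassed DMF, 0.005 M, rt
Reagents that add atoms: none
Why: NiCl2 is reduced by CrCl2 to zerovalent nickel, which inserts into the C2–I bond with retention of the Z geometry; transmetalation gives the trivalent alkenylchromium 18, whose C2 adds to the C1 aldehyde (intramolecular Nozaki–Hiyama–Kishi reaction, a known reaction type for 2-iodoallyl ethers). The only ring closed is the six-membered carbocycle, by 6-exo-trig attack on the C1=O bond with C2=C3 ending up endocyclic, which is possible only because step 4 placed iodine cis to C4. The one new stereocenter, the C1 carbinol, is left to substrate control by the adjacent C6 tiglate and need not be selective because step 9 erases it; C4, C5 and C6 are spectators and the neutral medium should not epimerise the α-acyloxy aldehyde. The step needs chemoselectivity for the aldehyde over the angelate, the tiglate and the silyl ether, which the low basicity and aldehyde preference of alkenylchromium reagents secure, whereas a lithium or magnesium reagent at C2 would attack the angelate carbonyl through a five-membered transition state. High dilution should favour ring closure over dimerisation.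

Step 9
Reactants: 19 cyclohexenol
Product: 20 (4S,5S,6R)-4-angeloyloxy-2-(tert-butyldiphenylsilyloxymethyl)-5-isopropyl-6-tigloyloxycyclohex-2-en-1-one
Conditions: Dess–Martin periodinane, CH2Cl2, 0 °C to rt
Reagents that add atoms: none
Why: Dess–Martin oxidation should converge both C1 epimers of the allylic alcohol on one enone under near-neutral conditions that neither epimerise C6 nor move the esters.

Step 10
Reactants: 20 silyl-protected enone
Product: 21 (4S,5S,6R)-4-angeloyloxy-2-(hydroxymethyl)-5-isopropyl-6-tigloyloxycyclohex-2-en-1-one (target)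
Conditions: HF·pyridine, pyridine, THF, 0 °C to rt
Reagents that add atoms: none
Why: Fluoride-mediated desilylation in a buffered, slightly acidic medium should free the C7 hydroxyl while avoiding the base-induced acyl migration, C6 epimerisation and ester elimination to which the enone is prone.

Compound list
1 | (R)-4-benzyl-3-(3-methylbutanoyl)oxazolidin-2-one | CC(C)CC(=O)N1[C@H](Cc2ccccc2)COC1=O | starting material
2 | (tert-butyldimethylsilyloxy)acetaldehyde | O=CCO[Si](C)(C)C(C)(C)C | starting material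
3 | (Z)-dibutylboron enolate of 1 | CCCCB(CCCC)O/C(=C\C(C)C)N1[C@H](Cc2ccccc2)COC1=O | intermediate
4 | (R)-4-benzyl-3-[(2R,3R)-4-(tert-butyldimethylsilyloxy)-3-hydroxy-2-isopropylbutanoyl]oxazolidin-2-one | O=C(N1[C@H](Cc2ccccc2)COC1=O)[C@H](C(C)C)[C@@H](O)CO[Si](C)(C)C(C)(C)C | intermediate
5 | (2R,3R)-4-(tert-butyldimethylsilyloxy)-3-hydroxy-2-isopropyl-N-methoxy-N-methylbutanamide | CON(C)C(=O)[C@H](C(C)C)[C@@H](O)CO[Si](C)(C)C(C)(C)C | intermediate
6 | tert-butyl(diphenyl)(prop-2-yn-1-yloxy)silane | C#CCO[Si](c1ccccc1)(c1ccccc1)C(C)(C)C | starting material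
7 | lithium acetylide of 6 | [Li]C#CCO[Si](c1ccccc1)(c1ccccc1)C(C)(C)C | intermediate
8 | (5R,6R)-7-(tert-butyldimethylsilyloxy)-1-(tert-butyldiphenylsilyloxy)-6-hydroxy-5-isopropylhept-2-yn-4-one | O=C(C#CCO[Si](c1ccccc1)(c1ccccc1)C(C)(C)C)[C@H](C(C)C)[C@@H](O)CO[Si](C)(C)C(C)(C)C | intermediate
9 | (2Z,5R,6R)-7-(tert-butyldimethylsilyloxy)-1-(tert-butyldiphenylsilyloxy)-6-hydroxy-2-iodo-5-isopropylhept-2-en-4-one | O=C(/C=C(\I)CO[Si](c1ccccc1)(c1ccccc1)C(C)(C)C)[C@H](C(C)C)[C@@H](O)CO[Si](C)(C)C(C)(C)C | intermediate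
10 | (E)-2-methylbut-2-enal (tiglaldehyde) | C/C=C(\C)C=O | starting material
11 | mixed hemiacetal of 9 (through O6) and 10, samarium-bound in the flask, drawn metal-free, hemiacetal carbon unassigned | O=C(/C=C(\I)CO[Si](c1ccccc1)(c1ccccc1)C(C)(C)C)[C@H](C(C)C)[C@@H](OC(O)/C(C)=C/C)CO[Si](C)(C)C(C)(C)C | intermediate
12 | (2Z,4R,5S,6R)-7-(tert-butyldimethylsilyloxy)-1-(tert-butyldiphenylsilyloxy)-4-hydroxy-2-iodo-5-isopropylhept-2-en-6-yl tiglate | O[C@@H](/C=C(\I)CO[Si](c1ccccc1)(c1ccccc1)C(C)(C)C)[C@H](C(C)C)[C@@H](OC(=O)/C(C)=C/C)CO[Si](C)(C)C(C)(C)C | intermediate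
13 | angelic acid, (Z)-2-methylbut-2-enoic acid | C/C=C(/C)C(=O)O | starting material
14 | angelic 2,4,6-trichlorobenzoic anhydride | C/C=C(/C)C(=O)OC(=O)c1c(Cl)cc(Cl)cc1Cl | intermediate
15 | open-chain 4-angelate 6-tiglate with C1–OTBS, C7–OTBDPS and C2–I (2Z,4R,5S,6R) | C/C=C(/C)C(=O)O[C@@H](/C=C(\I)CO[Si](c1ccccc1)(c1ccccc1)C(C)(C)C)[C@H](C(C)C)[C@@H](OC(=O)/C(C)=C/C)CO[Si](C)(C)C(C)(C)C | intermediate
16 | open-chain 4-angelate 6-tiglate with free C1–OH (2Z,4R,5S,6R) | C/C=C(/C)C(=O)O[C@@H](/C=C(\I)CO[Si](c1ccccc1)(c1ccccc1)C(C)(C)C)[C@H](C(C)C)[C@@H](OC(=O)/C(C)=C/C)CO | intermediate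
17 | open-chain C1 aldehyde, 4-angelate 6-tiglate, C2–I (2Z,4R,5S,6R) | C/C=C(/C)C(=O)O[C@@H](/C=C(\I)CO[Si](c1ccccc1)(c1ccccc1)C(C)(C)C)[C@H](C(C)C)[C@@H](OC(=O)/C(C)=C/C)C=O | intermediate
18 | alkenylchromium dichloride from 17 (CrCl2 group on C2, cis to C4) | C/C=C(/C)C(=O)O[C@@H](/C=C(\[Cr](Cl)Cl)CO[Si](c1ccccc1)(c1ccccc1)C(C)(C)C)[C@H](C(C)C)[C@@H](OC(=O)/C(C)=C/C)C=O | intermediate
19 | (4S,5S,6R)-4-angeloyloxy-2-(tert-butyldiphenylsilyloxymethyl)-5-isopropyl-6-tigloyloxycyclohex-2-en-1-ol, C1 unassigned | C/C=C(/C)C(=O)O[C@H]1C=C(CO[Si](c2ccccc2)(c2ccccc2)C(C)(C)C)C(O)[C@H](OC(=O)/C(C)=C/C)[C@H]1C(C)C | intermediate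
20 | (4S,5S,6R)-4-angeloyloxy-2-(tert-butyldiphenylsilyloxymethyl)-5-isopropyl-6-tigloyloxycyclohex-2-en-1-one | C/C=C(/C)C(=O)O[C@H]1C=C(CO[Si](c2ccccc2)(c2ccccc2)C(C)(C)C)C(=O)[C@H](OC(=O)/C(C)=C/C)[C@H]1C(C)C | intermediate
21 | (4S,5S,6R)-4-angeloyloxy-2-(hydroxymethyl)-5-isopropyl-6-tigloyloxycyclohex-2-en-1-one | C/C=C(/C)C(=O)O[C@H]1C=C(CO)C(=O)[C@H](OC(=O)/C(C)=C/C)[C@H]1C(C)C | target

Total step count: 10. Longest linear sequence: 10 steps (1 to 21).

Steps most likely to fail

Step 5. Hydride transfer from a conjugated, less electrophilic aldehyde may be slow. Three processes could then compete: attack of the C6 alkoxide on C2 with loss of iodide, reduction of the C–I bond by divalent samarium, and acyl migration from O6 to O4. The fallback brings the tiglate in by plain acylation instead of by redox transfer.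
- It sets out from 9, which is reduced in the same anti-selective way with 4-nitrobenzaldehyde, a proven fast hydride donor (SmI2, THF, −10 °C), to give the 6-(4-nitrobenzoate) F1.
- O4 is esterified as in step 6 to give the 4-angelate 6-(4-nitrobenzoate) F2.
- The activated benzoate is removed with K2CO3 in MeOH at 0 °C to give the 4-angelate 6-alcohol F3.
- O6 is acylated with tiglic acid (2,4,6-trichlorobenzoyl chloride, Et3N, DMAP, toluene), which comes back to the route at 15.

Step 8. The alkenylchromium may be protonated before it cyclises, may lose the allylic silyloxy group, or may react between molecules. The fallback closes the same bond by acylation at the ketone oxidation level.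
- It sets out from 17, which a Pinnick oxidation (NaClO2, NaH2PO4, 2-methylbut-2-ene, t-BuOH/H2O) converts to the carboxylic acid F4.
- EtSH and EDC give the S-ethyl thioester F5.
- Me3SnSnMe3 with Pd(PPh3)4 exchanges iodine for tin with retention to give the alkenylstannane F6.
- An intramolecular Liebeskind–Srogl coupling (Pd2(dba)3, tri(2-furyl)phosphine, CuOP(O)Ph2, THF, high dilution) comes back to the route at 20, so step 9 is no longer needed.

Step 4. Prolonged contact with acid and iodide may isomerise the Z iodoenone to E. The free C6 hydroxyl may cyclise onto C2, or the primary TBS ether may be partly lost. The fallback keeps the alkyne through the reduction.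
- It sets out from 8, which the Evans–Tishchenko reduction with 10 (as in step 5) converts to the propargylic alcohol 6-tiglate F7.
- A ruthenium-catalysed trans-hydrosilylation ([Cp*Ru(MeCN)3]PF6, BnMe2SiH, CH2Cl2, 0 °C) places silicon distal to the free O4 carbinol and cis to C4, and gives the (Z)-vinylsilane F8.
- Iododesilylation with retention (N-iodosuccinimide, (CF3)2CHOH, 0 °C) comes back to the route at 12.

Further compounds
F1 | step 5 | (2Z,4R,5S,6R)-4-hydroxy 6-(4-nitrobenzoate) analogue of 12 | O[C@@H](/C=C(\I)CO[Si](c1ccccc1)(c1ccccc1)C(C)(C)C)[C@H](C(C)C)[C@@H](OC(=O)c1ccc(cc1)[N+](=O)[O-])CO[Si](C)(C)C(C)(C)C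
F2 | step 5 | 4-angelate 6-(4-nitrobenzoate) | C/C=C(/C)C(=O)O[C@@H](/C=C(\I)CO[Si](c1ccccc1)(c1ccccc1)C(C)(C)C)[C@H](C(C)C)[C@@H](OC(=O)c1ccc(cc1)[N+](=O)[O-])CO[Si](C)(C)C(C)(C)C
F3 | step 5 | 4-angelate 6-alcohol | C/C=C(/C)C(=O)O[C@@H](/C=C(\I)CO[Si](c1ccccc1)(c1ccccc1)C(C)(C)C)[C@H](C(C)C)[C@@H](O)CO[Si](C)(C)C(C)(C)C
F4 | step 8 | C1 carboxylic acid from 17 | C/C=C(/C)C(=O)O[C@@H](/C=C(\I)CO[Si](c1ccccc1)(c1ccccc1)C(C)(C)C)[C@H](C(C)C)[C@@H](OC(=O)/C(C)=C/C)C(=O)O
F5 | step 8 | C1 S-ethyl thioester | C/C=C(/C)C(=O)O[C@@H](/C=C(\I)CO[Si](c1ccccc1)(c1ccccc1)C(C)(C)C)[C@H](C(C)C)[C@@H](OC(=O)/C(C)=C/C)C(=O)SCC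
F6 | step 8 | C2 trimethylstannyl C1 S-ethyl thioester | C/C=C(/C)C(=O)O[C@@H](/C=C(\[Sn](C)(C)C)CO[Si](c1ccccc1)(c1ccccc1)C(C)(C)C)[C@H](C(C)C)[C@@H](OC(=O)/C(C)=C/C)C(=O)SCC
F7 | step 4 | propargylic alcohol 6-tiglate | O[C@@H](C#CCO[Si](c1ccccc1)(c1ccccc1)C(C)(C)C)[C@H](C(C)C)[C@@H](OC(=O)/C(C)=C/C)CO[Si](C)(C)C(C)(C)C
F8 | step 4 | (Z)-C2-benzyldimethylsilyl alkene 6-tiglate | O[C@@H](/C=C(\[Si](C)(C)Cc1ccccc1)CO[Si](c1ccccc1)(c1ccccc1)C(C)(C)C)[C@H](C(C)C)[C@@H](OC(=O)/C(C)=C/C)CO[Si](C)(C)C(C)(C)C
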